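## The problem

Target 34 is a longipinane, numbered here as follows: C1 is the ketone, C2=C3 the alkene with its methyl on C3, C4 and C11 the bridgeheads, C5 the cyclobutane CH, C6 the gem-dimethyl carbon, C7 (OH), C8 (isovalerate) and C9 (angelate) the carbinol carbons, and C10 the methyl-bearing quaternary carbon. The cyclobutane C4–C5–C11–C10 is spanned across its C4/C11 diagonal by the enone bridge C1–C2–C3 and across its C5/C10 diagonal, on the opposite face, by the chain C6–C7–C8–C9, so that a verbenone-like bicyclo[3.1.1]heptenone and a seven-membered ring share the four-membered ring. Of the seven stereocentres (4R,5S,7S,8S,9S,10R,11R), C4, C5, C10 and C11 are locked together by the ring system, so only their absolute sense must be chosen, while C7–C9 carry a triol unit with O7 and O8 cis and O9 trans to both. C9 sits on C10: if it is present before the cyclobutane forms it can pass its configuration to the core, and later its substituent can steer an oxidant to the far face of a C7=C8 alkene. Three different oxygen functions on neighbouring carbons must be told apart, and only O8 is not next to a quaternary carbon. The angelate isomerises to the tiglate under acid, heat or nucleophilic catalysis, the strained ring next to an alkene rearranges through cations, and the four-membered ring would open by retro-Claisen cleavage if C1 and C5 were carbonyls at the same time. The key step is possible because C5 carries only hydrogen and C6, so it can begin as a cyclobutanone carbonyl, because C10, with its methyl and C9, is the disubstituted end of an E-trisubstituted alkene C10=C11, and because the C3 methyl can begin as a methylidene. The four-membered ring is then the [2+2] adduct of a ketene (C4=C5=O) and that alkene, joined by C1–C2–C3, and the precursor is a 3-methyl-2-enoyl chloride of the geranic acid type.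

## Retrosynthesis

**Esters (34 ⇒ 32 + 33; 32 ⇒ 31 ⇒ 29 + 30; 29 ⇒ 28).** The two acyl C–O bonds are cut last. The isovalerate goes on last because in diol 32 the O8 hydroxyl is the only one not flanked by a quaternary carbon. The angelate cannot be put on by steric selection (O7 and O9 are both neopentyl), so it is installed on alcohol 29, in which O7 and O8 are tied up as an acetonide. It also cannot be present earlier, because its own alkene would compete in the osmylation. The forward steps must acylate a hindered alcohol with retention of the Z geometry and then acylate one hydroxyl of a diol.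

**Diol (28 ⇒ 26 ⇒ 25).** The C7–O and C8–O bonds are cut together back to the C7=C8 alkene of 25. A syn-dihydroxylation is the only direct way to the cis-diol (epoxide opening would give trans). It removes two stereocentres and asks only that the oxidant come from the face opposite the C9 silyloxy group and leave the enone alone.

**Enone (25 ⇒ 24 ⇒ 23).** The C1 carbonyl is traced to an allylic methylene and the C2=C3 alkene to its exocyclic isomer 23. The C1 ketone is introduced only after C5 has ceased to be a carbonyl, since a 1,5-dione here is a non-enolisable β-diketone inside a four-membered ring. It must precede the osmylation, because an electron-rich C2=C3 alkene would be dihydroxylated before the hindered C7=C8 alkene.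

**Seven-membered ring (23 ⇒ 22).** The C7=C8 bond is cut by ring-closing metathesis. Closing at C5–C6 or C6–C7 would have to create a quaternary centre in the ring-forming event. Triene 22 has the two vinyl groups held cis on the cyclobutane, and the new alkene is exactly the one needed for the diol.

**C5 side chain (22 ⇒ 20 ⇒ 18 ⇒ 15 ⇒ 14 ⇒ 12 + 13, with 16 and 21).** The C5–C6 bond is cut as a C5=C6 alkene (olefination of ketone 12 with phosphonate 13). The two C6 methyls come from iodomethane 16, and the nitrile carbon becomes C7, methylenated with the ylide from 21. A nitrile is chosen over an ester because its anion is small enough to be quaternised next to the cyclobutane and because one hydride reduction gives the aldehyde. The only new stereocentre, C5, is set when hydride adds anti to the C9 substituent.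

**Key disconnection (12 ⇒ 11 ⇒ 10).** The C4–C10 and C5–C11 bonds are cut together. Both carbocycles of the bicyclo[3.1.1]heptanone and three stereocentres go back to an acyclic trienoyl chloride, 10, through vinylketene 11. Cutting only one cyclobutane bond (as in the first two alternatives below) leaves a cyclic precursor that itself needs a long synthesis. The forward reaction must choose the trisubstituted alkene, the crossed regiochemistry and one alkene face.

**Precursor (10 ⇒ 9 ⇒ 8 ⇒ 6 ⇒ 5 ⇒ 3 + 4; 3 ⇒ 1).** The acid chloride comes from ester 8 by hydrolysis to 9 and neutral chlorination, the silyl ether from 7, and the C8–C9 bond from addition of vinylmagnesium bromide 4 to enal 3, made by allylic oxidation of methyl geranate 1. The carbinol centre is resolved (5 to 6). Both enantiomers of 5 are accessible from the same resolution, which matters because the sense of induction in the key step is the uncertain point.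

## Roads not taken

**Alternative 1:** the cut is the C4–C10 bond alone. In a cis-fused himachalene A2 that carries a 9,10-epoxide and the 7,8-acetonide, MeAlCl2 would ionise the epoxide at C10; the C3=C4 alkene attacks through C4 and loss of a C2 proton gives 7,8-O-isopropylidene-longipin-2-en-9-ol A1.
- Merits: the logic follows the biogenesis; the epoxide delivers C9–OH with defined configuration; the triol pattern and the C2=C3 alkene are already in A1, so only C1 oxidation and the esters remain.
- Weak points: a four-membered ring must be closed by a cation–olefin reaction in competition with strain-free exits of the C10 cation (hydride shift to a C9 ketone, proton loss, attack through C3); the C8 oxygen next to the cationic centre slows ionisation; A2 itself, a seven-membered ring with four contiguous stereocentres and a face-defined epoxide, is not a short target.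
- Comparison: the endgame after A1 is shorter than the chosen one by the steps spent on C5 homologation, metathesis and dihydroxylation, and no facial gamble at C9 is needed. The chosen plan sets against this a ring-forming step of a known reaction class and a precursor reached in six steps from a C10 ester.

**Alternative 2:** the cut is C10–C11 together with the C1 carbonyl. In the bornene-type mesylate A4 the bridgehead alkoxide at C1 pushes C10 from C1 to C11, anti to the endo mesylate, and 9-O-(4-methoxybenzyl)-longipina-2,7-dien-1-one A3 forms in one step.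
- Merits: A3 already holds the cyclobutane, the enone and the C7=C8 alkene, so the alkene isomerisation and allylic oxidation of the chosen route (two of its least secure steps) are not needed; the migration is stereospecific.
- Weak points: the contraction runs uphill in strain and is paid for only by carbonyl formation, so fragmentation and elimination compete; A4 needs a bridgehead hydroxyl, an endo leaving group, the quaternary C10 with its C9 stereocentre and the seven-membered ring, all to be assembled through an intramolecular Diels–Alder reaction whose partners are electronically mismatched if the oxygens are carried directly.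
- Comparison: after its key step this road is better than the chosen one, since A3 needs only the osmylation and the esters. Before it, the chosen plan is far shorter and rests on a cycloaddition with direct precedent on the same substrate class.

**Alternative 3:** the cuts are C1–C11 and C3–C4. The enone bridge would be annulated onto the prochiral cyclobutanone A6 through its enamine with a chiral pyrrolidine: acylation at C11 with but-2-ynoyl chloride A7, then conjugate addition of the regenerated enamine from C4 to the ynone, to give 7-(dimethoxymethyl)-4,7-dimethylbicyclo[3.1.1]hept-3-ene-2,6-dione A5.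
- Merits: it is by far the shortest entry to the bicyclic core with the enone in place, and absolute configuration comes from desymmetrisation of A6 and not from a resolved stereocentre.
- Weak points: both bonds must form on one face of a four-membered ring, the second as a 6-endo-dig addition across the ring diagonal; the enamine of A6 is strained and its N-acylation by A7 competes; A5 is a non-enolisable β-diketone in a four-membered ring and would be opened by the amine, water or chloride in the same flask; later homologation would have to distinguish C5 from the C1 ketone, and C9 would have to be created on a nearly symmetric scaffold under reagent control.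
- Comparison: in step economy this road wins clearly if its key step works. The chosen plan sets against it a known cycloaddition, an adduct in which C5 is the only carbonyl while the side chain is attached, and a C9 centre that is in place from the start.

Key step: step 7

Assumption: the sense of facial induction in step 7 is taken from the staggered transition-state model described there and has not been established for this substrate; the route is written for that sense and the first fallback covers the opposite one.

## Route

Step 1
Reactants: 1 methyl geranate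
Product: 3 methyl (2E,6E)-3,7-dimethyl-8-oxoocta-2,6-dienoate, via allylic alcohol 2 (not isolated)
Conditions: SeO2 (1.2 equiv), 1,4-dioxane, H2O (trace), 90 °C
Reagents that add atoms: selenium dioxide, O=[Se]=O
Why: Riley allylic oxidation (ene reaction, then [2,3]-sigmatropic shift) attacks the electron-rich distal alkene and not the conjugated one, and takes the methyl trans to the chain, so the E-configured alcohol 2 forms and is oxidised on to the enal under the same conditions.

Step 2
Reactants: 3 methyl (2E,6E)-3,7-dimethyl-8-oxoocta-2,6-dienoate; 4 vinylmagnesium bromide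
Product: 5 methyl (2E,6E)-8-hydroxy-3,7-dimethyldeca-2,6,9-trienoate (racemic)
Conditions: CH2=CHMgBr (1.1 equiv), THF, −78 °C; aqueous work-up
Reagents that add atoms: vinylmagnesium bromide (4), C=C[Mg]Br
Why: Grignard 1,2-addition to the enal, which is far more electrophilic than the β,β-disubstituted enoate at −78 °C; the new carbinol centre forms as a racemate and is resolved in step 3.

Step 3
Reactants: 5 methyl (2E,6E)-8-hydroxy-3,7-dimethyldeca-2,6,9-trienoate (racemic)
Product: 6 methyl (2E,6E,8R)-8-hydroxy-3,7-dimethyldeca-2,6,9-trienoate
Conditions: Ti(OiPr)4 (0.2 equiv), L-(+)-diisopropyl tartrate (0.25 equiv), t-BuOOH (0.6 equiv), 4 Å molecular sieves, CH2Cl2, −20 °C; stopped shortly after half conversion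
Reagents that add atoms: none
Why: Sharpless kinetic resolution: with the L-(+)-tartrate the (S)-alcohol is epoxidised quickly at its trisubstituted alkene and the (R)-alcohol is recovered; epoxidation of the vinyl arm, for which the (R)-alcohol is the matched isomer, is intrinsically much slower because that alkene is monosubstituted.

Step 4
Reactants: 6 methyl (2E,6E,8R)-8-hydroxy-3,7-dimethyldeca-2,6,9-trienoate; 7 tert-butyldimethylsilyl chloride
Product: 8 methyl (2E,6E,8R)-8-(tert-butyldimethylsilyloxy)-3,7-dimethyldeca-2,6,9-trienoate
Conditions: TBSCl, imidazole, DMF, 25 °C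
Reagents that add atoms: tert-butyldimethylsilyl chloride (7), CC(C)(C)[Si](C)(C)Cl
Why: Standard silylation of a secondary alcohol; the silyl ether tolerates base, ketene generation, enolate alkylation, hydride reduction and metathesis, and later is the bulky group that directs the osmylation.

Step 5
Reactants: 8 methyl (2E,6E,8R)-8-(tert-butyldimethylsilyloxy)-3,7-dimethyldeca-2,6,9-trienoate
Product: 9 (2E,6E,8R)-8-(tert-butyldimethylsilyloxy)-3,7-dimethyldeca-2,6,9-trienoic acid
Conditions: LiOH·H2O, THF/MeOH/H2O, 45 °C; then 0.5 M HCl to pH 4 at 0 °C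
Reagents that add atoms: lithium hydroxide, [Li+].[OH-]
Why: Saponification by acyl–oxygen cleavage; the silyl ether is stable to hydroxide, and the acidification is kept cold and mild because the doubly allylic C–O bond ionises easily.

Step 6
Reactants: 9 (2E,6E,8R)-8-(tert-butyldimethylsilyloxy)-3,7-dimethyldeca-2,6,9-trienoic acid
Product: 10 (2E,6E,8R)-8-(tert-butyldimethylsilyloxy)-3,7-dimethyldeca-2,6,9-trienoyl chloride
Conditions: 1-chloro-N,N,2-trimethylprop-1-en-1-amine (1.2 equiv), CH2Cl2, 0 → 25 °C; concentrated and used crude
Reagents that add atoms: 1-chloro-N,N,2-trimethylprop-1-en-1-amine, CC(C)=C(Cl)N(C)C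
Why: Acid chloride formation with an α-chloroenamine under neutral conditions; no HCl is released (the by-product is an amide), which protects the doubly allylic silyl ether and the 2E geometry.

Step 7
Reactants: 10 (2E,6E,8R)-8-(tert-butyldimethylsilyloxy)-3,7-dimethyldeca-2,6,9-trienoyl chloride
Product: 12 (1R,5S,7S)-7-[(1R)-1-(tert-butyldimethylsilyloxy)prop-2-en-1-yl]-7-methyl-2-methylidenebicyclo[3.1.1]heptan-6-one, via vinylketene 11 (not isolated)
Conditions: Et3N (3 equiv), toluene, 110 °C, slow addition of 10 (final concentration about 0.01 M)
Reagents that add atoms: none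
Why: Et3N removes HCl from 10 in a 1,4-sense (chloride from C5, a proton from the C3 methyl, which lies cis to the acyl group across the C4=C3 alkene) and gives the cross-conjugated vinylketene 11; loss of a C2 methylene proton instead would give a linear dienylketene, whose E form cannot reach the alkene and whose Z form would close to the endocyclic C2=C3 isomer of 12, an expected minor by-product with the same skeleton. The closest known reaction type is the intramolecular vinylketene–alkene [2+2] cycloaddition of geranoyl- and farnesoyl-type chlorides to 2-methylidenebicyclo[3.1.1]heptan-6-ones. The thermal cycloaddition is asynchronous: the electrophilic ketene carbon C5 bonds first to the less substituted alkene carbon C11, closing the ring C5–C4–C3–C2–C1–C11 in a 6-exo sense, and C4 then closes the cyclobutanone onto C10, the carbon that best carries positive charge; this second bond also completes the six-membered carbocycle C1–C2–C3–C4–C10–C11, so the crossed (bridged) adduct results. Addition is suprafacial on the alkene, so the E geometry places the C10 methyl cis to C1, over the three-carbon bridge, and C9 on the open side next to the C5 carbonyl, while C4 can only become the cis bridgehead. The absolute configuration of C4, C10 and C11 follows from the alkene face that is attacked, and this is controlled by the (R)-centre C9: in the staggered transition structure the C9–H should point inside, over the forming four-membered ring where the ketene carbon arrives, the C9–C8 bond (the better donor and the larger group at short range) should lie anti to the incoming C4, and the C–O bond should lie near the alkene plane, where it withdraws least from the cationic C10. The step needs site selectivity for C10=C11 over the vinyl group (secured by tether length and alkene nucleophilicity), crossed regiochemistry (secured by the three-atom tether and the trisubstituted alkene) and facial selectivity (secured only by C9, the least certain element); slow addition at high dilution suppresses ketene dimerisation.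

Step 8
Reactants: 12 (1R,5S,7S)-7-[(1R)-1-(tert-butyldimethylsilyloxy)prop-2-en-1-yl]-7-methyl-2-methylidenebicyclo[3.1.1]heptan-6-one; 13 diethyl (cyanomethyl)phosphonate
Product: 14 2-{7-[(1R)-1-(tert-butyldimethylsilyloxy)prop-2-en-1-yl]-7-methyl-2-methylidenebicyclo[3.1.1]heptan-6-ylidene}acetonitrile (ring stereocentres as in 12; both alkene isomers)
Conditions: NaH, (EtO)2P(O)CH2CN, THF, 0 → 50 °C
Reagents that add atoms: diethyl (cyanomethyl)phosphonate (13), CCOP(=O)(CC#N)OCC
Why: Horner–Wadsworth–Emmons olefination of a strained, non-enolisable cyclobutanone (both α-carbons are bridgeheads) by a small stabilised carbanion that approaches from the side of the C1–C3 bridge; the geometry of the new alkene does not matter because C6 becomes sp3 in the next step.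

Step 9
Reactants: 14 2-{7-[(1R)-1-(tert-butyldimethylsilyloxy)prop-2-en-1-yl]-7-methyl-2-methylidenebicyclo[3.1.1]heptan-6-ylidene}acetonitrile
Product: 15 2-{7-[(1R)-1-(tert-butyldimethylsilyloxy)prop-2-en-1-yl]-7-methyl-2-methylidenebicyclo[3.1.1]heptan-6-yl}acetonitrile (cyanomethyl group on C5 anti to the C1–C3 bridge and cis to C9)
Conditions: Cu(OAc)2 (5 mol %), Xantphos (5 mol %), (EtO)2MeSiH (3 equiv), t-BuOH (3 equiv), toluene, 25 °C
Reagents that add atoms: none
Why: Conjugate reduction of a β,β-disubstituted unsaturated nitrile by a ligated CuH species; hydride reaches C5 from the face of the C1–C3 bridge because the opposite face is covered by the C9 substituent on C10, so C5–H ends syn to that bridge and C6 cis to C9, as the seven-membered ring requires; the polar mechanism avoids a cyclobutylcarbinyl radical at C6 and leaves the isolated alkenes untouched.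

Step 10
Reactants: 15 2-{7-[(1R)-1-(tert-butyldimethylsilyloxy)prop-2-en-1-yl]-7-methyl-2-methylidenebicyclo[3.1.1]heptan-6-yl}acetonitrile; 16 iodomethane
Product: 18 2-{7-[(1R)-1-(tert-butyldimethylsilyloxy)prop-2-en-1-yl]-7-methyl-2-methylidenebicyclo[3.1.1]heptan-6-yl}-2-methylpropanenitrile (ring stereocentres as in 15), via monomethyl nitrile 17 (not isolated)
Conditions: LiN(i-Pr)2 (1.2 equiv), THF, −78 °C, then MeI; LiN(i-Pr)2 (1.5 equiv), DMPU, −78 °C, then MeI, → 0 °C
Reagents that add atoms: iodomethane (16), CI
Why: Two successive α-alkylations of a nitrile; the slim, linear nitrile-stabilised anion tolerates the crowded position next to the cyclobutane and no other C–H in 15 is acidic enough to compete; the configuration of C6 in 17 is irrelevant.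

Step 11
Reactants: 18 2-{7-[(1R)-1-(tert-butyldimethylsilyloxy)prop-2-en-1-yl]-7-methyl-2-methylidenebicyclo[3.1.1]heptan-6-yl}-2-methylpropanenitrile
Product: 20 2-{7-[(1R)-1-(tert-butyldimethylsilyloxy)prop-2-en-1-yl]-7-methyl-2-methylidenebicyclo[3.1.1]heptan-6-yl}-2-methylpropanal (ring stereocentres as in 15), via aldimine 19 (not isolated)
Conditions: i-Bu2AlH (1.5 equiv), toluene, −78 → 0 °C; then aq. tartaric acid, 0 °C
Reagents that add atoms: water, O
Why: Partial reduction of a nitrile by i-Bu2AlH stops at the N-metallated aldimine, which is hydrolysed on work-up; the aldehyde has a quaternary α-carbon and can neither epimerise nor enolise.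

Step 12
Reactants: 20 2-{7-[(1R)-1-(tert-butyldimethylsilyloxy)prop-2-en-1-yl]-7-methyl-2-methylidenebicyclo[3.1.1]heptan-6-yl}-2-methylpropanal; 21 methyltriphenylphosphonium bromide
Product: 22 7-[(1R)-1-(tert-butyldimethylsilyloxy)prop-2-en-1-yl]-7-methyl-2-methylidene-6-(2-methylbut-3-en-2-yl)bicyclo[3.1.1]heptane (ring stereocentres as in 15)
Conditions: Ph3PCH3Br, KOt-Bu, THF, 0 → 25 °C
Reagents that add atoms: methyltriphenylphosphonium bromide (21), C[P+](c1ccccc1)(c1ccccc1)c1ccccc1.[Br-]
Why: Wittig methylenation with the unhindered non-stabilised ylide, which is reliable for neopentyl aldehydes.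

Step 13
Reactants: 22 7-[(1R)-1-(tert-butyldimethylsilyloxy)prop-2-en-1-yl]-7-methyl-2-methylidene-6-(2-methylbut-3-en-2-yl)bicyclo[3.1.1]heptane
Product: 23 (9R)-9-(tert-butyldimethylsilyloxy)longipin-7-ene in which the C3 methyl is an exocyclic methylidene (C4, C5, C10 and C11 as in 34)
Conditions: second-generation Grubbs catalyst, (H2IMes)(PCy3)Cl2Ru=CHPh (10 mol %), toluene (0.005 M), 80 °C
Reagents that add atoms: none
Why: Ring-closing metathesis of two vinyl groups held parallel on the same face of the cyclobutane (1,3-cis on C5 and C10), helped by the gem-dimethyl group; it closes the seven-membered ring with a cis C7=C8 alkene, while the 1,1-disubstituted methylidene reacts more slowly and, lying on the other face, cannot close a ring.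

Step 14
Reactants: 23 (9R)-9-(tert-butyldimethylsilyloxy)longipin-7-ene with exocyclic C3 methylidene
Product: 24 (9R)-9-(tert-butyldimethylsilyloxy)longipina-2,7-diene
Conditions: Pd/C (10 wt % Pd, saturated with H2, then kept under Ar), cyclohexane, 25 °C
Reagents that add atoms: none
Why: Alkene isomerisation by Pd–H addition–elimination moves the exposed exocyclic alkene into the ring to the more stable trisubstituted isomer, the change known for the exocyclic-to-endocyclic pinene pair; C4 is a bridgehead, so the double bond can only move towards C2, and the C7=C8 alkene is shielded by C6 and by the silyloxy-bearing C9.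

Step 15
Reactants: 24 (9R)-9-(tert-butyldimethylsilyloxy)longipina-2,7-diene
Product: 25 (9R)-9-(tert-butyldimethylsilyloxy)longipina-2,7-dien-1-one
Conditions: CrO3, 3,5-dimethylpyrazole, CH2Cl2, −20 °C
Reagents that add atoms: chromium trioxide, O=[Cr](=O)=O
Why: Allylic oxidation of the pinene-to-verbenone type by the CrO3–3,5-dimethylpyrazole complex: C1 is the only methylene allylic to the electron-rich trisubstituted alkene (C4 is a bridgehead), whereas the C9–H is buried between the quaternary C10 and the silyl group.

Step 16
Reactants: 25 (9R)-9-(tert-butyldimethylsilyloxy)longipina-2,7-dien-1-one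
Product: 26 (7S,8S,9S)-9-(tert-butyldimethylsilyloxy)-7,8-dihydroxylongipin-2-en-1-one (7,8-cis-diol trans to O9)
Conditions: OsO4 (5 mol %), N-methylmorpholine N-oxide, acetone/H2O, 25 °C; Na2SO3 work-up
Reagents that add atoms: osmium tetroxide, O=[Os](=O)(=O)=O; N-methylmorpholine N-oxide, C[N+]1([O-])CCOCC1; water, O
Why: Upjohn dihydroxylation: suprafacial addition gives the 7,8-cis-diol, and OsO4 approaches C7=C8 from the face opposite the bulky C9 silyloxy group (the two faces are otherwise nearly equivalent, each bearing one C6 methyl), which sets C7 and C8 trans to O9; the hindered, electron-poor enone is not attacked.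

Step 17
Reactants: 26 (7S,8S,9S)-9-(tert-butyldimethylsilyloxy)-7,8-dihydroxylongipin-2-en-1-one; 27 2,2-dimethoxypropane
Product: 28 (7S,8S,9S)-9-(tert-butyldimethylsilyloxy)-7,8-(isopropylidenedioxy)longipin-2-en-1-one
Conditions: Me2C(OMe)2, pyridinium p-toluenesulfonate (cat.), CH2Cl2, 25 °C
Reagents that add atoms: 2,2-dimethoxypropane (27), COC(C)(C)OC
Why: Transketalisation of a cis-1,2-diol to its acetonide; O7 and O8 are masked together so that O9 can be acylated alone.

Step 18
Reactants: 28 (7S,8S,9S)-9-(tert-butyldimethylsilyloxy)-7,8-(isopropylidenedioxy)longipin-2-en-1-one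
Product: 29 (7S,8R,9S)-9-hydroxy-7,8-(isopropylidenedioxy)longipin-2-en-1-one (same spatial arrangement as 28; the C8 descriptor changes by priority only)
Conditions: Bu4NF, AcOH (1:1), THF, 25 → 45 °C
Reagents that add atoms: none
Why: Fluoride cleavage of the silyl ether; buffering with acetic acid keeps the medium near neutral for the enone.

Step 19
Reactants: 29 (7S,8R,9S)-9-hydroxy-7,8-(isopropylidenedioxy)longipin-2-en-1-one; 30 angelic acid
Product: 31 (7S,8S,9S)-9-angeloyloxy-7,8-(isopropylidenedioxy)longipin-2-en-1-one
Conditions: angelic acid, 2,4,6-trichlorobenzoyl chloride, Et3N, toluene, 25 °C; then 29, 80 °C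
Reagents that add atoms: angelic acid (30), C/C=C(/C)C(=O)O
Why: Yamaguchi-type esterification through the mixed anhydride, run without a nucleophilic pyridine catalyst, the established way to acylate hindered secondary alcohols with angelic acid while keeping the Z geometry.

Step 20
Reactants: 31 (7S,8S,9S)-9-angeloyloxy-7,8-(isopropylidenedioxy)longipin-2-en-1-one
Product: 32 (7S,8S,9S)-9-angeloyloxy-7,8-dihydroxylongipin-2-en-1-one
Conditions: AcOH/H2O (4:1), 45 °C
Reagents that add atoms: none
Why: Mild acid hydrolysis of the acetonide; the enoate and the enone tolerate aqueous acetic acid, and the trans arrangement of O9 and O8 disfavours acyl migration.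

Step 21
Reactants: 32 (7S,8S,9S)-9-angeloyloxy-7,8-dihydroxylongipin-2-en-1-one; 33 3-methylbutanoic anhydride
Product: 34 (4R,5S,7S,8S,9S,10R,11R)-9-angeloyloxy-7-hydroxy-8-(3-methylbutanoyloxy)longipin-2-en-1-one
Conditions: (i-BuCO)2O (1.1 equiv), 4-(dimethylamino)pyridine (cat.), pyridine, CH2Cl2, −20 → 0 °C
Reagents that add atoms: 3-methylbutanoic anhydride (33), CC(C)CC(=O)OC(=O)CC(C)C
Why: Site-selective acylation of a diol: O8 is the only hydroxyl not next to a quaternary carbon, whereas O7 is neopentyl, so one equivalent of anhydride at low temperature should stop at the 8-monoester.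

## Compound list

1 | methyl geranate | CC(C)=CCC/C(C)=C/C(=O)OC | starting material
2 | methyl (2E,6E)-8-hydroxy-3,7-dimethylocta-2,6-dienoate | OC/C(C)=C/CC/C(C)=C/C(=O)OC | intermediate (not isolated)
3 | methyl (2E,6E)-3,7-dimethyl-8-oxoocta-2,6-dienoate | O=C/C(C)=C/CC/C(C)=C/C(=O)OC | intermediate
4 | vinylmagnesium bromide | C=C[Mg]Br | starting material
5 | methyl (2E,6E)-8-hydroxy-3,7-dimethyldeca-2,6,9-trienoate, racemic | C=CC(O)/C(C)=C/CC/C(C)=C/C(=O)OC | intermediate
6 | methyl (2E,6E,8R)-8-hydroxy-3,7-dimethyldeca-2,6,9-trienoate | O[C@@H](/C(C)=C/CC/C(C)=C/C(=O)OC)C=C | intermediate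
7 | tert-butyldimethylsilyl chloride | CC(C)(C)[Si](C)(C)Cl | starting material
8 | methyl (2E,6E,8R)-8-(tert-butyldimethylsilyloxy)-3,7-dimethyldeca-2,6,9-trienoate | CC(C)(C)[Si](C)(C)O[C@@H](/C(C)=C/CC/C(C)=C/C(=O)OC)C=C | intermediate
9 | (2E,6E,8R)-8-(tert-butyldimethylsilyloxy)-3,7-dimethyldeca-2,6,9-trienoic acid | CC(C)(C)[Si](C)(C)O[C@@H](/C(C)=C/CC/C(C)=C/C(=O)O)C=C | intermediate
10 | (2E,6E,8R)-8-(tert-butyldimethylsilyloxy)-3,7-dimethyldeca-2,6,9-trienoyl chloride | CC(C)(C)[Si](C)(C)O[C@@H](/C(C)=C/CC/C(C)=C/C(Cl)=O)C=C | intermediate
11 | (6E,8R)-8-(tert-butyldimethylsilyloxy)-7-methyl-3-methylidenedeca-1,6,9-trien-1-one (vinylketene) | CC(C)(C)[Si](C)(C)O[C@@H](/C(C)=C/CCC(=C)C=C=O)C=C | intermediate (not isolated)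
12 | (1R,5S,7S)-7-[(1R)-1-(tert-butyldimethylsilyloxy)prop-2-en-1-yl]-7-methyl-2-methylidenebicyclo[3.1.1]heptan-6-one | CC(C)(C)[Si](C)(C)O[C@@H]([C@@]1(C)[C@@H]2CCC(=C)[C@H]1C2=O)C=C | intermediate
13 | diethyl (cyanomethyl)phosphonate | CCOP(=O)(CC#N)OCC | starting material
14 | 6-(cyanomethylidene) derivative of 12, both alkene isomers | CC(C)(C)[Si](C)(C)O[C@@H]([C@@]1(C)[C@@H]2CCC(=C)[C@H]1C2=CC#N)C=C | intermediate
15 | C5 cyanomethyl compound, C6 anti to the C1–C3 bridge and cis to C9 | CC(C)(C)[Si](C)(C)O[C@@H]([C@@]1(C)[C@@H]2CCC(=C)[C@H]1[C@@H]2CC#N)C=C | intermediate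
16 | iodomethane | CI | starting material
17 | monomethylated nitrile, both C6 epimers | CC(C)(C)[Si](C)(C)O[C@@H]([C@@]1(C)[C@@H]2CCC(=C)[C@H]1[C@@H]2C(C)C#N)C=C | intermediate (not isolated)
18 | gem-dimethyl nitrile | CC(C)(C)[Si](C)(C)O[C@@H]([C@@]1(C)[C@@H]2CCC(=C)[C@H]1[C@@H]2C(C)(C)C#N)C=C | intermediate
19 | aldimine of 20 | CC(C)(C)[Si](C)(C)O[C@@H]([C@@]1(C)[C@@H]2CCC(=C)[C@H]1[C@@H]2C(C)(C)C=N)C=C | intermediate (not isolated)
20 | neopentyl aldehyde (C7) | CC(C)(C)[Si](C)(C)O[C@@H]([C@@]1(C)[C@@H]2CCC(=C)[C@H]1[C@@H]2C(C)(C)C=O)C=C | intermediate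
21 | methyltriphenylphosphonium bromide | C[P+](c1ccccc1)(c1ccccc1)c1ccccc1.[Br-] | starting material
22 | triene with vinyl groups on C6 and C9 | CC(C)(C)[Si](C)(C)O[C@@H]([C@@]1(C)[C@@H]2CCC(=C)[C@H]1[C@@H]2C(C)(C)C=C)C=C | intermediate
23 | (9R)-9-(tert-butyldimethylsilyloxy)longipin-7-ene with exocyclic C3 methylidene | CC(C)(C)[Si](C)(C)O[C@@H]1C=CC(C)(C)[C@@H]2[C@H]3CCC(=C)[C@@H]2[C@@]13C | intermediate
24 | (9R)-9-(tert-butyldimethylsilyloxy)longipina-2,7-diene | CC(C)(C)[Si](C)(C)O[C@@H]1C=CC(C)(C)[C@@H]2[C@H]3CC=C(C)[C@@H]2[C@@]13C | intermediate
25 | (9R)-9-(tert-butyldimethylsilyloxy)longipina-2,7-dien-1-one | CC(C)(C)[Si](C)(C)O[C@@H]1C=CC(C)(C)[C@@H]2[C@H]3C(=O)C=C(C)[C@@H]2[C@@]13C | intermediate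
26 | (7S,8S,9S)-9-(tert-butyldimethylsilyloxy)-7,8-dihydroxylongipin-2-en-1-one | CC(C)(C)[Si](C)(C)O[C@@H]1[C@@H](O)[C@@H](O)C(C)(C)[C@@H]2[C@H]3C(=O)C=C(C)[C@@H]2[C@@]13C | intermediate
27 | 2,2-dimethoxypropane | COC(C)(C)OC | starting material
28 | (7S,8S,9S)-9-(tert-butyldimethylsilyloxy)-7,8-(isopropylidenedioxy)longipin-2-en-1-one | CC(C)(C)[Si](C)(C)O[C@@H]1[C@@H](OC4(C)C)[C@@H](O4)C(C)(C)[C@@H]2[C@H]3C(=O)C=C(C)[C@@H]2[C@@]13C | intermediate
29 | (7S,8R,9S)-9-hydroxy-7,8-(isopropylidenedioxy)longipin-2-en-1-one | O[C@@H]1[C@@H](OC4(C)C)[C@@H](O4)C(C)(C)[C@@H]2[C@H]3C(=O)C=C(C)[C@@H]2[C@@]13C | intermediate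
30 | angelic acid, (Z)-2-methylbut-2-enoic acid | C/C=C(/C)C(=O)O | starting material
31 | (7S,8S,9S)-9-angeloyloxy-7,8-(isopropylidenedioxy)longipin-2-en-1-one | C/C=C(/C)C(=O)O[C@@H]1[C@@H](OC4(C)C)[C@@H](O4)C(C)(C)[C@@H]2[C@H]3C(=O)C=C(C)[C@@H]2[C@@]13C | intermediate
32 | (7S,8S,9S)-9-angeloyloxy-7,8-dihydroxylongipin-2-en-1-one | C/C=C(/C)C(=O)O[C@@H]1[C@@H](O)[C@@H](O)C(C)(C)[C@@H]2[C@H]3C(=O)C=C(C)[C@@H]2[C@@]13C | intermediate
33 | 3-methylbutanoic anhydride | CC(C)CC(=O)OC(=O)CC(C)C | starting material
34 | (4R,5S,7S,8S,9S,10R,11R)-9-angeloyloxy-7-hydroxy-8-(3-methylbutanoyloxy)longipin-2-en-1-one | C/C=C(/C)C(=O)O[C@@H]1[C@@H](OC(=O)CC(C)C)[C@@H](O)C(C)(C)[C@@H]2[C@H]3C(=O)C=C(C)[C@@H]2[C@@]13C | target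

## Step count and least certain steps

Total: 21 steps, all in one line from methyl geranate (longest linear sequence 21 steps).

**Step 7 (key step).** The most likely failure is weak or reversed facial discrimination, because the alkene carries only hydrogen cis to C9 and the conformational preference about C9–C10 is therefore small. A second concern is loss of material to ketene dimerisation, since the allylic oxygen lowers the nucleophilicity of the alkene. With weak discrimination the two adducts are diastereomers and can be separated. With reversed discrimination the fallback sets out from 5 and returns at 15; it uses the enantiomeric series and corrects C9 under reagent control once the cyclobutanone carbonyl is gone. Resolution of 5 with D-(−)-diisopropyl tartrate leaves the (8S)-alcohol F1. Silylation gives the ester F2, saponification the acid F3 and the chloroenamine the acid chloride F4. Cycloaddition then gives the C9-epimeric bicyclic ketone F5 with the required ring configuration. Olefination and CuH reduction as in steps 8 and 9 give the unsaturated nitrile F6 and the saturated nitrile F7. Bu4NF frees the epimeric allylic alcohol F8, Dess–Martin periodinane gives the vinyl ketone F9, and reduction with catecholborane and (S)-2-methyl-CBS-oxazaborolidine (quaternary C10 as the large group, vinyl as the small one) gives the (9R)-alcohol F10, which is silylated to 15.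

**Step 14.** The most likely failure is migration or saturation of the wrong alkene: the Pd–H catalyst may move C7=C8 towards the silyl enol ether position or hydrogenate the methylidene. The fallback sets out from 23 and returns at 25, so it also bypasses step 15; it removes the exocyclic carbon and rebuilds the enone by carbonyl transposition. OsO4/NaIO4 cleaves the exposed methylidene to the C3 ketone F11. LiN(i-Pr)2 followed by N-tert-butylbenzenesulfinimidoyl chloride dehydrogenates it (only C2 can enolise) to the C1=C2 enone F12. MeLi with CeCl3 adds to C3 to give the tertiary allylic alcohol F13, and pyridinium chlorochromate, (C5H5NH)CrO3Cl, brings about oxidative 1,3-transposition to 25.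

**Step 15.** The most likely failure is competing hydrogen abstraction at C9–H, which is allylic to C7=C8 and α to the silyloxy group, leading to oxidation of the wrong ring. The fallback sets out from 24 and returns at 25; it makes C9–H electron-poor for the oxidation. Bu4NF gives the dienol F14 and Ac2O with 4-(dimethylamino)pyridine the acetate F15. CrO3/3,5-dimethylpyrazole then oxidises C1 to the enone acetate F16, K2CO3 in MeOH frees the hydroxy enone F17, and TBSOTf with 2,6-lutidine returns 25.

**Step 13.** The most likely failure is slow loading of the catalyst onto either vinyl group (one neopentyl, one flanked by the silyloxy carbon and C10), followed by catalyst decay and alkene migration by Ru–H species. The fallback sets out from 20 and returns at 23 and uses relay metathesis. Wittig reaction of 20 with the ylide from (hex-5-en-1-yl)triphenylphosphonium bromide gives the relay tetraene F18. The catalyst loads at its unhindered terminal alkene, expels cyclopentene and is thereby delivered to C7, from where it closes onto the C8 vinyl group to give 23.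

**Step 19.** The most likely failure is incomplete acylation of the hindered C9 hydroxyl, or Z-to-E isomerisation of the angelate at the temperature needed. The fallback sets out from 29 and returns at 31 and builds the Z-alkene on the ester. Acylation of 29 with 2-[bis(2,2,2-trifluoroethoxy)phosphoryl]propanoic acid (dicyclohexylcarbodiimide, 4-(dimethylamino)pyridine) gives the phosphonopropionate F19. Still–Gennari olefination with acetaldehyde (KN(SiMe3)2, 18-crown-6, THF, −78 °C) then gives 31.

## Further compounds

F1 | step 7 | methyl (2E,6E,8S)-8-hydroxy-3,7-dimethyldeca-2,6,9-trienoate | O[C@H](/C(C)=C/CC/C(C)=C/C(=O)OC)C=C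
F2 | step 7 | methyl (2E,6E,8S)-8-(tert-butyldimethylsilyloxy)-3,7-dimethyldeca-2,6,9-trienoate | CC(C)(C)[Si](C)(C)O[C@H](/C(C)=C/CC/C(C)=C/C(=O)OC)C=C
F3 | step 7 | (2E,6E,8S)-8-(tert-butyldimethylsilyloxy)-3,7-dimethyldeca-2,6,9-trienoic acid | CC(C)(C)[Si](C)(C)O[C@H](/C(C)=C/CC/C(C)=C/C(=O)O)C=C
F4 | step 7 | (2E,6E,8S)-8-(tert-butyldimethylsilyloxy)-3,7-dimethyldeca-2,6,9-trienoyl chloride | CC(C)(C)[Si](C)(C)O[C@H](/C(C)=C/CC/C(C)=C/C(Cl)=O)C=C
F5 | step 7 | C9 epimer of 12, (1R,5S,7S)-7-[(1S)-1-(tert-butyldimethylsilyloxy)prop-2-en-1-yl]-7-methyl-2-methylidenebicyclo[3.1.1]heptan-6-one | CC(C)(C)[Si](C)(C)O[C@H]([C@@]1(C)[C@@H]2CCC(=C)[C@H]1C2=O)C=C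
F6 | step 7 | C9 epimer of 14 | CC(C)(C)[Si](C)(C)O[C@H]([C@@]1(C)[C@@H]2CCC(=C)[C@H]1C2=CC#N)C=C
F7 | step 7 | C9 epimer of 15 | CC(C)(C)[Si](C)(C)O[C@H]([C@@]1(C)[C@@H]2CCC(=C)[C@H]1[C@@H]2CC#N)C=C
F8 | step 7 | desilylated C9-epimeric allylic alcohol | O[C@H]([C@@]1(C)[C@@H]2CCC(=C)[C@H]1[C@@H]2CC#N)C=C
F9 | step 7 | C9 vinyl ketone | C=CC(=O)[C@@]1(C)[C@@H]2CCC(=C)[C@H]1[C@@H]2CC#N
F10 | step 7 | (9R)-allylic alcohol, desilyl 15 | O[C@@H]([C@@]1(C)[C@@H]2CCC(=C)[C@H]1[C@@H]2CC#N)C=C
F11 | step 14 | C3 ketone from cleavage of the methylidene of 23 | CC(C)(C)[Si](C)(C)O[C@@H]1C=CC(C)(C)[C@@H]2[C@H]3CCC(=O)[C@@H]2[C@@]13C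
F12 | step 14 | C1=C2 enone with C3 carbonyl | CC(C)(C)[Si](C)(C)O[C@@H]1C=CC(C)(C)[C@@H]2[C@H]3C=CC(=O)[C@@H]2[C@@]13C
F13 | step 14 | tertiary allylic alcohol at C3, either epimer | CC(C)(C)[Si](C)(C)O[C@@H]1C=CC(C)(C)[C@@H]2[C@H]3C=CC(C)(O)[C@@H]2[C@@]13C
F14 | step 15 | (9R)-longipina-2,7-dien-9-ol | O[C@@H]1C=CC(C)(C)[C@@H]2[C@H]3CC=C(C)[C@@H]2[C@@]13C
F15 | step 15 | (9R)-9-acetoxylongipina-2,7-diene | CC(=O)O[C@@H]1C=CC(C)(C)[C@@H]2[C@H]3CC=C(C)[C@@H]2[C@@]13C
F16 | step 15 | (9R)-9-acetoxylongipina-2,7-dien-1-one | CC(=O)O[C@@H]1C=CC(C)(C)[C@@H]2[C@H]3C(=O)C=C(C)[C@@H]2[C@@]13C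
F17 | step 15 | (9R)-9-hydroxylongipina-2,7-dien-1-one | O[C@@H]1C=CC(C)(C)[C@@H]2[C@H]3C(=O)C=C(C)[C@@H]2[C@@]13C
F18 | step 13 | relay tetraene, (Z)-hepta-1,6-dienyl group on C6 in place of vinyl | CC(C)(C)[Si](C)(C)O[C@@H]([C@@]1(C)[C@@H]2CCC(=C)[C@H]1[C@@H]2C(C)(C)/C=C\CCCC=C)C=C
F19 | step 19 | 9-O-{2-[bis(2,2,2-trifluoroethoxy)phosphoryl]propanoyl} derivative of 29 | CC(C(=O)O[C@@H]1[C@@H](OC4(C)C)[C@@H](O4)C(C)(C)[C@@H]2[C@H]3C(=O)C=C(C)[C@@H]2[C@@]13C)P(=O)(OCC(F)(F)F)OCC(F)(F)F
A1 | alternative 1 | 7,8-O-isopropylidene-longipin-2-en-9-ol | O[C@@H]1[C@@H](OC5(C)C)[C@@H](O5)C(C)(C)[C@@H]2[C@H]3CC=C(C)[C@@H]2[C@@]13C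
A2 | alternative 1 | cis-fused 9,10-epoxy-7,8-(isopropylidenedioxy)himachal-3-ene | C[C@@]12O[C@@H]1[C@H]3OC(C)(C)O[C@H]3C(C)(C)[C@H]4C=C(C)CC[C@@H]24
A3 | alternative 2 | 9-O-(4-methoxybenzyl)-longipina-2,7-dien-1-one | COc1ccc(CO[C@@H]2C=CC(C)(C)[C@@H]3[C@H]4C(=O)C=C(C)[C@@H]3[C@@]24C)cc1
A4 | alternative 2 | bornene-type bridgehead alcohol with endo mesylate at C11 | COc1ccc(CO[C@@H]2C=CC(C)(C)[C@@H]3[C@@H](OS(C)(=O)=O)[C@@]4(O)C=C(C)[C@@H]3[C@@]24C)cc1
A5 | alternative 3 | 7-(dimethoxymethyl)-4,7-dimethylbicyclo[3.1.1]hept-3-ene-2,6-dione | COC(OC)[C@@]1(C)[C@@H]2C(=O)C=C(C)[C@H]1C2=O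
A6 | alternative 3 | 3-(dimethoxymethyl)-3-methylcyclobutan-1-one | COC(OC)C1(C)CC(=O)C1
A7 | alternative 3 | but-2-ynoyl chloride | CC#CC(Cl)=O
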